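The target is read as a 5,10-epoxygermacranolide (C1–C10 carbocycle, ether O between C5 and C10). Ring A (O–C5–C6–C7–C8–C9–C10) is the ring of (S)-carvone with the ether oxygen inserted into its enone C=C bond: ozonolysis gives a keto-aldehyde, crotylboration sets C4/C5, and ketalisation–allylation closes ring A and sets C10. Because C5 and C10 flank the ether oxygen and carry their arms cis on ring A, ring-closing metathesis of this cis-2,7-dialkenyl oxepane forms C2=C3 and closes ring B (O–C5–C4–C3–C2–C1–C10), the last ring. The lactone is in place from step 3; its methylene is masked only for the final hydrogenation.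

Key step: step 9

Remark on locants: germacranolide numbering is used for the target and late intermediates (lactone C12(=O)–O–C8 closed on C7 through C11, methylene C13, methyl C14 on C10, methyl C15 on C4, ester oxygen on C9). Carvone C1, C2, C3, C4, C5, C6 become C9, C10, C5, C6, C7, C8; its isopropenyl group becomes C11, C12 (the methyl) and C13. The target is (4S,5R,7R,8R,9S,10R).

Remark on uncontrolled centres: the anomeric carbon of 7, the two trioxolane carbons of 13 and C11 of 22, 23 and 25 are written without configuration, because each is destroyed again.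

Step 1
Reactants: 1 (S)-(+)-carvone; 2 2-(phenylsulfonyl)-3-phenyloxaziridine
Product: 4 (5R,6R)-6-hydroxy-2-methyl-5-(prop-1-en-2-yl)cyclohex-2-en-1-one (trans-6-hydroxycarvone), via lithium dienolate 3 (not isolated)
Conditions: LDA, THF, −78 °C; then 2, −78 °C; then AcOH
Reagents that add atoms: 2-(phenylsulfonyl)-3-phenyloxaziridine O=S(=O)(N1OC1c1ccccc1)c1ccccc1
Why: Kinetic α′-deprotonation of the enone followed by electrophilic enolate hydroxylation with the oxaziridine (Davis oxidation) should place the future C8 oxygen anti to the adjacent isopropenyl group, giving the trans ketol.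

Step 2
Reactants: 4 trans-6-hydroxycarvone; 5 tert-butyl hydroperoxide
Product: 6 (5R,6R)-6-hydroxy-5-(3-hydroxyprop-1-en-2-yl)-2-methylcyclohex-2-en-1-one
Conditions: SeO2 (cat.), tBuOOH, salicylic acid (cat.), CH2Cl2, rt
Reagents that add atoms: tert-butyl hydroperoxide CC(C)(C)OO
Why: Catalytic SeO2 allylic oxidation (ene reaction, then [2,3]-shift) should hydroxylate the methyl group of the electron-rich 1,1-disubstituted alkene in preference to the allylic positions of the electron-poor enone, and any enal formed converges in step 3; no stereocentre is formed.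

Step 3
Reactants: 6 diol
Product: 8 (3aR,7aR)-6-methyl-3-methylidene-3a,4-dihydro-1-benzofuran-2,7(3H,7aH)-dione, via lactol 7 (not isolated)
Conditions: MnO2 (excess), CH2Cl2, rt
Reagents that add atoms: none
Why: MnO2 oxidises the primary allylic alcohol to the enal, the neighbouring trans hydroxyl closes the allylic lactol, and this is oxidised on to the trans-fused α-methylene lactone (oxidative lactonisation of a 2-methylene-1,4-diol) without touching a stereocentre.

Step 4
Reactants: 8 enone lactone
Product: 9 (3aR,7R,7aR)-7-hydroxy-6-methyl-3-methylidene-3a,4,7,7a-tetrahydro-1-benzofuran-2(3H)-one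
Conditions: NaBH4, CeCl3·7H2O, MeOH, −78 °C
Reagents that add atoms: none
Why: Luche 1,2-reduction should deliver hydride axially to the enone carbonyl of the conformationally locked trans-fused bicycle, giving the equatorial C9 alcohol trans to the C8 lactone oxygen (the sense of the carvone to cis-carveol reduction), while CeCl3 and low temperature suppress conjugate reduction of the methylene lactone.

Step 5
Reactants: 9 allylic alcohol; 10 3-methylbutanoyl chloride
Product: 11 (3aR,7R,7aR)-6-methyl-3-methylidene-2-oxo-2,3,3a,4,7,7a-hexahydro-1-benzofuran-7-yl 3-methylbutanoate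
Conditions: 10, pyridine, DMAP (cat.), CH2Cl2, 0 °C to rt
Reagents that add atoms: 3-methylbutanoyl chloride CC(C)CC(Cl)=O
Why: DMAP-catalysed acylation of the only free hydroxyl installs the 3-methylbutanoate of the target, which later also serves as the participating group at C9.

Step 6
Reactants: 11 allylic ester; 12 ozone
Product: 14 (1S)-1-[(2R,3R)-4-methylidene-5-oxo-3-(2-oxoethyl)oxolan-2-yl]-2-oxopropyl 3-methylbutanoate, via ozonide 13 (not isolated)
Conditions: O3, CH2Cl2, −78 °C (Sudan Red 7B end point); then PPh3, −78 °C to rt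
Reagents that add atoms: ozone [O-][O+]=O
Why: Ozonolysis with reductive work-up should cleave the electron-rich trisubstituted ring alkene far faster than the electron-poor conjugated methylene, unveiling the C5 aldehyde and the C10 methyl ketone without affecting a stereocentre.

Step 7
Reactants: 14 keto-aldehyde; 15 diisopropyl (4R,5R)-2-[(2E)-but-2-en-1-yl]-1,3,2-dioxaborolane-4,5-dicarboxylate
Product: 17 (1S)-1-[(2R,3R)-3-[(2R,3S)-2-hydroxy-3-methylpent-4-en-1-yl]-4-methylidene-5-oxooxolan-2-yl]-2-oxopropyl 3-methylbutanoate, via borate ester 16 (not isolated)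
Conditions: 15, 4 Å molecular sieves, toluene, −78 °C; then aq NaHCO3
Reagents that add atoms: diisopropyl (4R,5R)-2-[(2E)-but-2-en-1-yl]-1,3,2-dioxaborolane-4,5-dicarboxylate C/C=C/CB1O[C@@H](C(=O)OC(C)C)[C@@H](O1)C(=O)OC(C)C
Why: Roush crotylboration through a chair transition state is chemoselective for the aldehyde over the ketone; the (E)-crotyl unit sets the C4 methyl anti to the C5 hydroxyl and the (R,R)-tartrate directs attack to the Si face of the aldehyde, which should give (4S,5R).

Step 8
Reactants: 17 hydroxy ketone; 18 allyltrimethylsilane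
Product: 19 ring A diene, (4S,5R,7R,8R,9S,10R)-10-allyl-5-[(2S)-but-3-en-2-yl]-10-methyloxepane trans-fused at C7–C8 to the 11(13)-methylene 12,8-lactone, 9-(3-methylbutanoate)
Conditions: allylSiMe3 (10 equiv), TMSOTf (0.3 equiv), CH2Cl2, −78 to −40 °C
Reagents that add atoms: allyltrimethylsilane C=CC[Si](C)(C)C
Why: Intramolecular silyl-modified Sakurai reaction: the C5 hydroxyl condenses with the C10 ketone to the seven-membered cyclic oxocarbenium ion (both hemiketal epimers converge on it), the C9 ester participates from its own face as a dioxolenium ion, and the allylsilane should therefore attack trans to the ester, which places the allyl group cis to the C5 arm on ring A and sets C10 as R.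

Step 9
Reactants: 19 ring A diene
Product: 20 (2Z,4S,5R,7R,8R,9S,10R)-9-(3-methylbutanoyloxy)-5,10-epoxygermacra-2,11(13)-dien-12,8-olide
Conditions: RuCl2(=CHPh)(PCy3)(H2IMes) (second-generation Grubbs catalyst, 5 mol %), CH2Cl2 (2 mM), 40 °C
Reagents that add atoms: none
Why: Olefin metathesis through ruthenium alkylidene and ruthenacyclobutane intermediates: the carbene should load on the unhindered allyl terminus at C10, add to the vinyl group on C4 and release ethylene, forming the C2=C3 bond. The closest known reaction type is the ring-closing metathesis of cis-2,6-dialkenyl tetrahydropyrans and cis-2,5-dialkenyl tetrahydrofurans to oxygen-bridged cycloalkenes. Ring B (O–C5–C4–C3–C2–C1–C10) is closed as a seven-membered ring in the bridging mode across the ether oxygen, the cis alkene being the only geometry this ring allows. No stereocentre is created: C4, C5 and C10 are already fixed, and the step only requires the cis relation of the two arms on C5 and C10 that steps 7 and 8 provide. The selectivity needed is ring closure over oligomerisation and over engagement of the C11=C13 methylene; high dilution and the seven-membered ring size serve the first, and the electron-poor 1,1-disubstituted methylene, held on the opposite face of ring A, should not compete.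

Step 10
Reactants: 20 bridged diene; 21 dimethylamine
Product: 22 13-(dimethylamino)-11,13-dihydro derivative of 20 (C11 epimers)
Conditions: Me2NH (2 M in THF), MeOH, 0 °C to rt
Reagents that add atoms: dimethylamine CNC
Why: Aza-Michael addition of dimethylamine to the exocyclic enoate masks the methylene lactone as a Mannich base so that the next step sees only one alkene; the new C11 centre is inconsequential.

Step 11
Reactants: 22 amine adduct
Product: 23 (4S,5R,7R,8R,9S,10R)-13-(dimethylamino)-9-(3-methylbutanoyloxy)-5,10-epoxygermacran-12,8-olide (C11 epimers)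
Conditions: H2 (1 atm), Pd/C, EtOAc, rt
Reagents that add atoms: none
Why: Heterogeneous hydrogenation saturates the disubstituted C2=C3 alkene, the only alkene left, and creates no stereocentre since C2 and C3 become methylene groups.

Step 12
Reactants: 23 saturated amine; 24 iodomethane
Product: 26 (4S,5R,7R,8R,9S,10R)-9-(3-methylbutanoyloxy)-5,10-epoxygermacr-11(13)-en-12,8-olide (CNP0274454.1), via ammonium iodide 25 (not isolated)
Conditions: MeI, THF, rt; then aq NaHCO3, EtOAc, rt
Reagents that add atoms: none
Why: Exhaustive N-methylation followed by base-induced β-elimination of trimethylamine from the β-ammonio lactone (E1cB, Hofmann type) should regenerate the C11=C13 methylene under conditions that leave the ester and all stereocentres untouched.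

Compound list

1 | (S)-(+)-carvone | CC1=CC[C@@H](CC1=O)C(C)=C | starting material
2 | 2-(phenylsulfonyl)-3-phenyloxaziridine (racemic) | O=S(=O)(N1OC1c1ccccc1)c1ccccc1 | starting material
3 | lithium cross-conjugated dienolate of carvone | [Li]OC1=C[C@@H](C(C)=C)CC=C1C | intermediate (not isolated)
4 | (5R,6R)-6-hydroxy-2-methyl-5-(prop-1-en-2-yl)cyclohex-2-en-1-one | C=C(C)[C@H]1CC=C(C)C(=O)[C@@H]1O | intermediate
5 | tert-butyl hydroperoxide | CC(C)(C)OO | starting material
6 | (5R,6R)-6-hydroxy-5-(3-hydroxyprop-1-en-2-yl)-2-methylcyclohex-2-en-1-one | C=C(CO)[C@H]1CC=C(C)C(=O)[C@@H]1O | intermediate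
7 | (3aR,7aR)-2-hydroxy-6-methyl-3-methylidene-3,3a,4,7a-tetrahydro-1-benzofuran-7(2H)-one (anomers) | C=C1C(O)O[C@@H]2[C@@H]1CC=C(C)C2=O | intermediate (not isolated)
8 | (3aR,7aR)-6-methyl-3-methylidene-3a,4-dihydro-1-benzofuran-2,7(3H,7aH)-dione | C=C1C(=O)O[C@@H]2[C@@H]1CC=C(C)C2=O | intermediate
9 | (3aR,7R,7aR)-7-hydroxy-6-methyl-3-methylidene-3a,4,7,7a-tetrahydro-1-benzofuran-2(3H)-one | C=C1C(=O)O[C@@H]2[C@@H]1CC=C(C)[C@H]2O | intermediate
10 | 3-methylbutanoyl chloride | CC(C)CC(Cl)=O | starting material
11 | (3aR,7R,7aR)-6-methyl-3-methylidene-2-oxo-2,3,3a,4,7,7a-hexahydro-1-benzofuran-7-yl 3-methylbutanoate | C=C1C(=O)O[C@@H]2[C@@H]1CC=C(C)[C@H]2OC(=O)CC(C)C | intermediate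
12 | ozone | [O-][O+]=O | starting material
13 | secondary ozonide of 11 (1,2,4-trioxolane across the former ring alkene) | C=C1C(=O)O[C@@H]2[C@@H]1CC1OOC(C)(O1)[C@H]2OC(=O)CC(C)C | intermediate (not isolated)
14 | (1S)-1-[(2R,3R)-4-methylidene-5-oxo-3-(2-oxoethyl)oxolan-2-yl]-2-oxopropyl 3-methylbutanoate | C=C1C(=O)O[C@@H]([C@H](OC(=O)CC(C)C)C(C)=O)[C@@H]1CC=O | intermediate
15 | diisopropyl (4R,5R)-2-[(2E)-but-2-en-1-yl]-1,3,2-dioxaborolane-4,5-dicarboxylate | C/C=C/CB1O[C@@H](C(=O)OC(C)C)[C@@H](O1)C(=O)OC(C)C | starting material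
16 | tartrate borate ester of 17 (boron on the C5 oxygen) | C=C1C(=O)O[C@@H]([C@H](OC(=O)CC(C)C)C(C)=O)[C@@H]1C[C@@H](OB1O[C@@H](C(=O)OC(C)C)[C@@H](O1)C(=O)OC(C)C)[C@@H](C)C=C | intermediate (not isolated)
17 | (1S)-1-[(2R,3R)-3-[(2R,3S)-2-hydroxy-3-methylpent-4-en-1-yl]-4-methylidene-5-oxooxolan-2-yl]-2-oxopropyl 3-methylbutanoate | C=C1C(=O)O[C@@H]([C@H](OC(=O)CC(C)C)C(C)=O)[C@@H]1C[C@@H](O)[C@@H](C)C=C | intermediate
18 | allyltrimethylsilane | C=CC[Si](C)(C)C | starting material
19 | ring A diene: (4S,5R,7R,8R,9S,10R)-10-allyl-5-[(2S)-but-3-en-2-yl]-10-methyloxepane, trans-fused 11(13)-methylene 12,8-lactone, 9-(3-methylbutanoate) | C=C1C(=O)O[C@@H]2[C@@H]1C[C@@H](O[C@](C)(CC=C)[C@H]2OC(=O)CC(C)C)[C@@H](C)C=C | intermediate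
20 | (2Z,4S,5R,7R,8R,9S,10R)-9-(3-methylbutanoyloxy)-5,10-epoxygermacra-2,11(13)-dien-12,8-olide | C=C1C(=O)O[C@@H]2[C@@H]1C[C@H]1O[C@](C)(CC=C[C@@H]1C)[C@H]2OC(=O)CC(C)C | intermediate
21 | dimethylamine | CNC | starting material
22 | 13-(dimethylamino)-11,13-dihydro derivative of 20 (C11 epimers) | CN(C)CC1C(=O)O[C@@H]2[C@@H]1C[C@H]1O[C@](C)(CC=C[C@@H]1C)[C@H]2OC(=O)CC(C)C | intermediate
23 | (4S,5R,7R,8R,9S,10R)-13-(dimethylamino)-9-(3-methylbutanoyloxy)-5,10-epoxygermacran-12,8-olide (C11 epimers) | CN(C)CC1C(=O)O[C@@H]2[C@@H]1C[C@H]1O[C@](C)(CCC[C@@H]1C)[C@H]2OC(=O)CC(C)C | intermediate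
24 | iodomethane | CI | starting material
25 | N,N,N-trimethylammonium iodide of 23 | C[N+](C)(C)CC1C(=O)O[C@@H]2[C@@H]1C[C@H]1O[C@](C)(CCC[C@@H]1C)[C@H]2OC(=O)CC(C)C.[I-] | intermediate (not isolated)
26 | (4S,5R,7R,8R,9S,10R)-9-(3-methylbutanoyloxy)-5,10-epoxygermacr-11(13)-en-12,8-olide, CNP0274454.1 | C=C1C(=O)O[C@@H]2[C@@H]1C[C@H]1O[C@](C)(CCC[C@@H]1C)[C@H]2OC(=O)CC(C)C | target

Total step count: 12. Longest linear sequence: 12 steps, from 1.

Steps most likely to fail

1. Step 8. The ring A oxocarbenium ion may be intercepted by the pendant vinyl group on C4 (Prins closure or 2-oxonia-Cope allyl shift) before the allylsilane arrives, and weak ester participation would erode facial control at C10. The fallback sets out from 14. Anti-selective propargylation with the allenylzinc reagent made from (R)-but-3-yn-2-yl methanesulfonate (Pd(OAc)2, PPh3, Et2Zn, THF, −20 °C; net inversion at the propargylic carbon) should give homopropargylic alcohol F1 with the same C4/C5 configuration. The same TMSOTf/allylSiMe3 ketalisation–allylation then runs on a substrate whose alkyne cannot engage the cation and gives ring A enyne F2. Semi-hydrogenation of the terminal alkyne (H2, Pd/CaCO3, Pb(OAc)2, quinoline, EtOAc) comes back to the route at 19.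

2. Step 9. Oligomerisation by cross-metathesis may outrun ring closure if the conformer with both arms pseudo-axial is thinly populated, or the carbene may be held back by chelation to the C9 ester. The fallback sets out from 19. Cleavage of both monosubstituted alkenes (OsO4 cat., NaIO4, 2,6-lutidine, dioxane/H2O; the electron-poor methylene reacts more slowly) should give dialdehyde F3. Intramolecular reductive carbonyl coupling (McMurry reaction, TiCl3(DME)1.5, Zn–Cu, DME, slow addition) then forms the same C2=C3 alkene and comes back to the route at 20.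

3. Step 2. The allylic oxidation may stall, over-oxidise, or attack the ketol instead of the isopropenyl methyl group. The fallback sets out from 4. Ene-type allylic chlorination (Ca(OCl)2, solid CO2, CH2Cl2/H2O, 0 °C) should give allylic chloride F4. N-Methylmorpholine N-oxide (MeCN, rt) then oxidises the chloride to the enal, which closes to lactol 7 and is oxidised with MnO2 as in step 3, so the fallback comes back to the route at 8.

Further compounds

F1 | step 8 | (1S)-1-[(2R,3R)-3-[(2R,3S)-2-hydroxy-3-methylpent-4-yn-1-yl]-4-methylidene-5-oxooxolan-2-yl]-2-oxopropyl 3-methylbutanoate | C=C1C(=O)O[C@@H]([C@H](OC(=O)CC(C)C)C(C)=O)[C@@H]1C[C@@H](O)[C@@H](C)C#C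
F2 | step 8 | ring A enyne: analogue of 19 with a (2S)-but-3-yn-2-yl arm on C5 | C=C1C(=O)O[C@@H]2[C@@H]1C[C@@H](O[C@](C)(CC=C)[C@H]2OC(=O)CC(C)C)[C@@H](C)C#C
F3 | step 9 | dialdehyde: analogue of 19 with 2-oxoethyl on C10 and 1-oxopropan-2-yl on C5 | C=C1C(=O)O[C@@H]2[C@@H]1C[C@@H](O[C@](C)(CC=O)[C@H]2OC(=O)CC(C)C)[C@@H](C)C=O
F4 | step 2 | (5R,6R)-5-(3-chloroprop-1-en-2-yl)-6-hydroxy-2-methylcyclohex-2-en-1-one | C=C(CCl)[C@H]1CC=C(C)C(=O)[C@@H]1O
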